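Abbreviations: prenyl = 3-methylbut-2-en-1-yl; TES = triethylsilyl; TBS = tert-butyldimethylsilyl; TIPS = triisopropylsilyl. Flavanone numbering (O1, C2–C4, C4a, C5–C8, C8a; rings A, B, C) is used for the target.

## The problem

6,8-Diprenylnaringenin (20) is a flavanone: a chroman-4-one (ring C fused to ring A) with a 4-hydroxyphenyl group (ring B) at C2. Ring A is a fully substituted phloroglucinol nucleus, with oxygen at C5, C7 and C8a, prenyl at C6 and C8, and the ketone carbon C4 on C4a, so the acyl group has to be placed between two oxygens on a ring with no other free position. C2 (S) is the only stereocentre, so nothing in the molecule can direct it and it must come from a catalyst or reagent. Once made it is fragile: it is a benzylic ether carbon β to the ketone, lost by retro-oxa-Michael ring opening under base and by ionization under acid. Each prenyl group sits next to a phenol and closes to a chroman under Brønsted or Lewis acid. The prenyl groups also exclude hydrogenolysis and electrophilic halogenation, and with them benzyl ethers, methyl ethers and Friedel–Crafts acylation. The feature that opens a way through is that a 2,4-diprenylphloroglucinol nucleus has exactly one hydrogen-bearing ring carbon, the future C4a, and it lies ortho to the oxygen that becomes O1. An acyl group parked on that oxygen can be moved to C4a by light alone.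

## Retrosynthesis

**20 from 19.** Only three O–Si bonds are cut. Silyl ethers are the one phenol protection that comes off (buffered fluoride) without acid, hydrogen or a strong Lewis acid, so both the prenyl groups and C2 are safe. The forward step must keep the medium buffered so that ring C stays closed.

**19 from 17, and 17 from 16.** The O1–C2 bond is cut. Closing it by conjugate addition to an enone would pass through a planar intermediate and give racemic material. Closing it by SN2 displacement at a preformed carbinol transfers a stereocentre that can be made reliably elsewhere. The precursor 17 is open-chain, has one free phenol (the one that becomes O1) and an (R)-carbinol; inversion gives (2S). The forward Mitsunobu reaction must run without ionization of the electron-rich benzylic carbon and without β-elimination. 17 comes from 16 by removal of one alkyl silyl ether in the presence of three aryl silyl ethers, which fixes TES for the carbinol.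

**16 from 14 (key disconnection).** The aryl ketone bond C4–C4a is cut. A Friedel–Crafts or thermal Fries acylation would make it with Lewis acid and cyclize the prenyl groups. An aryl-metal route has no handle, because halogenating a prenylated ring is not selective. Read as a 1,3-shift of the acyl group from oxygen to carbon, the C–C bond problem becomes an esterification: 14 is the ester of the acid on the very oxygen that later becomes O1. The forward photolysis, through dienone 15, must put the acyl group on the single free ring carbon. The two spectator phenols are silylated in 14 so that no phenolic O–H lies beside a prenyl double bond in the excited state and so that 16 emerges with one free phenol.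

**14 from 13, and 13 from 12 and 4.** Two O–Si bonds and the ester C–O bond are cut, giving two fragments of similar size. In 4 the two hydroxyls flanked by one prenyl group and one hydrogen are equivalent and more accessible than the one between two prenyl groups. The forward step therefore asks for mono-acylation of a symmetrical triol, handled by an excess of the cheap partner 4.

**4 from 1 and 2.** Two aryl–CH2 bonds are cut. Any two ring carbons of 1 are meta to each other, so two C-prenylations (through 3) can only give the 2,4-pattern. The price is a modest, chromatographic first step from commodity chemicals.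

**12 from 11, 10, 9, and 9 from 6 and 7.** The silyl ether and methyl ester are adjusted (12 from 11 from 10). The stereocentre is cut back to the ketone 9, because catalytic hydrogenation of a β-keto ester is the most dependable way to a 3-aryl-3-hydroxypropanoate and needs no auxiliary. 9 is cut at its C2–C3 bond into the benzoate 6 and methyl acetate 7 (crossed Claisen condensation through enolate 8). 6 is the TIPS ether of 5; TIPS is chosen because it survives enolates, light and the Mitsunobu step.

## Roads not taken

**Alternative 1: benzannulation of ring A onto a chiral dihydropyranone.**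
- Cut: C4a–C5 and C8–C8a, so that ring A is built last.
- Forward step: the ketene-acetal diene A3 (1-methoxy-2,4-diprenyl-1,3-bis(trimethylsilyloxy)buta-1,3-diene) would add across C5=C6 of the bromodihydropyranone A2. Loss of HBr and methanol would aromatize to the 4'-O-TBS flavanone A1.
- Merits: it is the most convergent plan. It avoids the statistical prenylation of phloroglucinol, carries C2 from an asymmetric hetero-Diels–Alder step without touching it again, and ends one fluoride step from 20. In step count it would beat the chosen route.
- Weak points: A2 is a vinylogous ester, and its C5=C6 bond is a poor two-carbon partner for a diene substituted at both reacting ends. After the first C–C bond forms, the enolate can expel the ring oxygen from C6 instead of bromide; that would open ring C and lose the C8a oxygen. The aromatization then needs base or acid in the presence of the C2 ether. A3, with four substituents and two prenyl groups, must also be made with defined geometry.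
- Comparison: the chosen plan is longer, but each of its steps belongs to an established reaction class, whereas this key step would itself need to be developed.

**Alternative 2: asymmetric conjugate reduction of the flavone.**
- Cut: the C2–H and C3–H bonds.
- Forward step: a copper hydride LCuH (L a chiral bisphosphine, made from Cu(OAc)2 and a silane) would add hydride to C2 of the tris-MOM flavone A5 and give the (2S)-flavanone A4.
- Merits: all intermediates are achiral and flat until the last skeletal step. Chirality comes from a catalyst at the end, and no substitution at a cation-prone benzylic carbon is needed. In that respect it is better than the chosen plan.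
- Weak points: A5 is a 2-aryl-γ-pyrone, a doubly donor-substituted vinylogous ester shielded by the 5-alkoxy group and much less reactive than the enones and enoates on which such reductions are established. Reduction of the carbonyl and retro-oxa-Michael opening of the resulting enolate both threaten the outcome. Making A5 needs oxidative or acidic ring closure on a prenylated ring, and the three MOM groups of A4 must come off with acid next to two prenyl groups.
- Comparison: the chosen plan answers with a hydrogenation and an SN2 closure whose stereochemical course is understood, and with a fluoride end-game.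

**Alternative 3: Petasis–Ferrier rearrangement.**
- Cut: C2–C3.
- Forward step: a chiral aluminium Lewis acid of the (binaphtholate)AlMe kind would ionize the C2–O3 bond of the 4-methylene-1,3-benzodioxine A7, and the enolate carbon would attack the oxocarbenium ion to give the tris-TBS flavanone A6.
- Merits: it forms ring C and the C2–C3 bond in one step from an acetal that is easy to assemble (acetal formation, then carbonyl methylenation with Cp2TiMe2). A6 differs from 19 only in one silyl group, so the end-game is equally short.
- Weak points: ionization erases the acetal stereocentre. All selectivity would have to come from the Lewis acid acting on a loosely bound oxocarbenium/enolate pair, which is not established for this rearrangement. The same Lewis acid can reopen the product by retro-oxa-Michael reaction and can attack the prenyl groups and aryl silyl ethers of the electron-rich ring.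
- Comparison: the chosen plan needs two more operations to close ring C (unmasking, then Mitsunobu reaction), but its stereocentre is made by a predictable catalyst-controlled step.

Key step: step 9

Remark: the ring carbon that becomes sp3 in dienone 15 is formed without control and disappears on enolization, so 15 is drawn without a descriptor there.

## Route

Step 1
Reactants: 1 phloroglucinol; 2 prenyl bromide
Product: 4 2,4-diprenylphloroglucinol, via 2-prenylphloroglucinol 3 (not isolated)
Conditions: 2 (2.1 equiv), DBU (2.2 equiv), THF, 0 °C to rt; chromatography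
Reagents that add atoms: none
Why: Base-mediated C-alkylation of the ambident phloroglucinolate (ring carbon attacks the allylic bromide); any two ring carbons of 1 are meta, so the second prenyl group can only give the 2,4-isomer, and two equivalents of 2 leave one ring carbon free.

Step 2
Reactants: 5 methyl 4-hydroxybenzoate
Product: 6 methyl 4-(triisopropylsilyloxy)benzoate
Conditions: TIPSCl, imidazole, DMF, rt
Reagents that add atoms: triisopropylsilyl chloride, CC(C)[Si](Cl)(C(C)C)C(C)C
Why: Standard phenol silylation; the bulky aryl TIPS ether should survive the ester enolate, the photolysis and the Mitsunobu step and fall to fluoride at the end.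

Step 3
Reactants: 6 methyl 4-(triisopropylsilyloxy)benzoate; 7 methyl acetate
Product: 9 methyl 3-oxo-3-[4-(triisopropylsilyloxy)phenyl]propanoate, via methyl acetate lithium enolate 8 (not isolated)
Conditions: 7 (3 equiv), LiN(i-Pr)2 (3 equiv), THF, −78 °C; then 6, −78 to −20 °C; aq NH4Cl
Reagents that add atoms: none
Why: Crossed Claisen condensation: only 7 can be enolized, the benzoate 6 is the only acylating partner, and deprotonation of the β-keto ester product drives the reaction.

Step 4
Reactants: 9 methyl 3-oxo-3-[4-(triisopropylsilyloxy)phenyl]propanoate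
Product: 10 methyl (3R)-3-hydroxy-3-[4-(triisopropylsilyloxy)phenyl]propanoate
Conditions: H2 (50 bar), RuCl2[(S)-BINAP](dmf)n (1 mol %), MeOH, 50 °C
Reagents that add atoms: none
Why: Noyori asymmetric hydrogenation of a β-keto ester: the substrate chelates divalent ruthenium through both carbonyls and hydride is delivered inside the chelate. The (S)-ligand should give the (R)-aryl carbinol, in the same spatial sense in which it gives (S)-3-hydroxybutanoate; the descriptor differs because aryl outranks CH2CO2Me. The configuration of 10 is to be confirmed before going on.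

Step 5
Reactants: 10 methyl (3R)-3-hydroxy-3-[4-(triisopropylsilyloxy)phenyl]propanoate
Product: 11 methyl (3R)-3-(triethylsilyloxy)-3-[4-(triisopropylsilyloxy)phenyl]propanoate
Conditions: TESCl, imidazole, DMF, 0 °C to rt
Reagents that add atoms: triethylsilyl chloride, CC[Si](Cl)(CC)CC
Why: Silylation of the secondary alcohol; TES is chosen so that weak acid can later remove it without touching the aryl silyl ethers.

Step 6
Reactants: 11 methyl (3R)-3-(triethylsilyloxy)-3-[4-(triisopropylsilyloxy)phenyl]propanoate
Product: 12 (3R)-3-(triethylsilyloxy)-3-[4-(triisopropylsilyloxy)phenyl]propanoic acid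
Conditions: Me3SnOH (4 equiv), 1,2-dichloroethane, 70 °C; cold 0.1 M aq HCl wash
Reagents that add atoms: trimethyltin hydroxide, C[Sn](C)(C)O
Why: Trimethyltin hydroxide hydrolysis of a methyl ester delivers hydroxide from tin to the carbonyl under near-neutral conditions, which should avoid E1cB loss of silanolate and cleavage of the aryl silyl ether by aqueous alkali.

Step 7
Reactants: 12 (3R)-3-(triethylsilyloxy)-3-[4-(triisopropylsilyloxy)phenyl]propanoic acid; 4 2,4-diprenylphloroglucinol
Product: 13 3,5-dihydroxy-2,4-diprenylphenyl (3R)-3-(triethylsilyloxy)-3-[4-(triisopropylsilyloxy)phenyl]propanoate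
Conditions: 4 (3 equiv), EDC·HCl, DMAP (0.2 equiv), CH2Cl2, 0 °C to rt, slow addition of 12
Reagents that add atoms: none
Why: Steglich esterification; the two equivalent hydroxyls flanked by one prenyl group and one hydrogen should be acylated in preference to the one between two prenyl groups, and the excess of 4 (recovered) should hold back double acylation.

Step 8
Reactants: 13 3,5-dihydroxy-2,4-diprenylphenyl (3R)-3-(triethylsilyloxy)-3-[4-(triisopropylsilyloxy)phenyl]propanoate
Product: 14 3,5-bis(tert-butyldimethylsilyloxy)-2,4-diprenylphenyl (3R)-3-(triethylsilyloxy)-3-[4-(triisopropylsilyloxy)phenyl]propanoate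
Conditions: TBSOTf (2.5 equiv), 2,6-lutidine (4 equiv), CH2Cl2, −78 to 0 °C
Reagents that add atoms: tert-butyldimethylsilyl triflate, CC(C)(C)[Si](C)(C)OS(=O)(=O)C(F)(F)F
Why: A silyl triflate with a hindered pyridine base silylates both remaining phenols, including the one between the prenyl groups, with no nucleophile present that could cleave or move the aryl ester.

Step 9
Reactants: 14 3,5-bis(tert-butyldimethylsilyloxy)-2,4-diprenylphenyl (3R)-3-(triethylsilyloxy)-3-[4-(triisopropylsilyloxy)phenyl]propanoate
Product: 16 (3R)-1-[4,6-bis(tert-butyldimethylsilyloxy)-2-hydroxy-3,5-diprenylphenyl]-3-(triethylsilyloxy)-3-[4-(triisopropylsilyloxy)phenyl]propan-1-one, via 6-acylcyclohexa-2,4-dienone 15 (not isolated)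
Conditions: hν (254 nm, quartz), degassed cyclohexane (0.005 M), rt; stopped at partial conversion, 14 recycled
Reagents that add atoms: none
Why: Excitation of the aryl ester chromophore homolyses the ArO–C(O) bond and gives, inside the solvent cage, a 3,5-bis(silyloxy)-2,4-diprenylphenoxyl radical and an acyl radical; bonding at the one hydrogen-bearing ortho carbon gives dienone 15, which enolizes to the chelated 2-hydroxyaryl ketone 16 and so forms C4–C4a. The closest known reaction is the photo-Fries rearrangement of aryl alkanoates and aryl 3-arylpropanoates, including 3,5-dioxygenated phenyl esters, to 2-hydroxyaryl ketones. No ring is closed and no stereocentre is set: the sp3 ring carbon of 15 is transient, and the (R)-carbinol, two bonds from the radical centre, is not involved. Site selectivity is needed among the two ortho carbons and the para carbon that carry the phenoxyl spin; the substrate secures it because the prenyl-bearing positions can only give dienones that cannot aromatize and that should fall back to the radical pair or be lost as minor by-products. Cage recombination must also outrun decarbonylation, which should be slow because it would give an unstabilized primary alkyl radical. Both spectator phenols are silylated, so no phenolic O–H flanks a prenyl double bond in the excited state and the photocyclization known for ortho-allylphenols is switched off. The product is shielded from further photolysis by fast excited-state proton transfer within its O–H···O=C chelate. The neutral, reagent-free conditions should leave the prenyl groups and all four silyl ethers intact.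

Step 10
Reactants: 16 (3R)-1-[4,6-bis(tert-butyldimethylsilyloxy)-2-hydroxy-3,5-diprenylphenyl]-3-(triethylsilyloxy)-3-[4-(triisopropylsilyloxy)phenyl]propan-1-one
Product: 17 (3R)-1-[4,6-bis(tert-butyldimethylsilyloxy)-2-hydroxy-3,5-diprenylphenyl]-3-hydroxy-3-[4-(triisopropylsilyloxy)phenyl]propan-1-one
Conditions: AcOH/THF/H2O (3:1:1), rt
Reagents that add atoms: none
Why: Acid hydrolysis of silyl ethers depends on the basicity of the oxygen and the size of the silicon group, so the alkyl TES ether should cleave while the aryl TBS and TIPS ethers stay; acetic acid is too weak to ionize the benzylic carbinol or to cyclize a prenyl group.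

Step 11
Reactants: 17 (3R)-1-[4,6-bis(tert-butyldimethylsilyloxy)-2-hydroxy-3,5-diprenylphenyl]-3-hydroxy-3-[4-(triisopropylsilyloxy)phenyl]propan-1-one
Product: 19 (2S)-5,7-bis(tert-butyldimethylsilyloxy)-6,8-diprenyl-2-[4-(triisopropylsilyloxy)phenyl]chroman-4-one, via alkoxyphosphonium phenoxide 18 (not isolated)
Conditions: PPh3 (1.5 equiv), DIAD (1.5 equiv), toluene (0.01 M), 0 °C
Reagents that add atoms: none
Why: Intramolecular Mitsunobu etherification, known for 3-aryl-3-hydroxy-1-(2-hydroxyaryl)propan-1-ones: the single free phenol protonates the PPh3–DIAD betaine, the carbinol is activated as 18, and 6-exo-tet SN2 attack by the phenoxide inverts (R) to (2S). Toluene, low temperature and dilution are chosen to disfavour ionization and intermolecular reaction.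

Step 12
Reactants: 19 (2S)-5,7-bis(tert-butyldimethylsilyloxy)-6,8-diprenyl-2-[4-(triisopropylsilyloxy)phenyl]chroman-4-one
Product: 20 6,8-diprenylnaringenin
Conditions: TBAF (4 equiv), AcOH (4 equiv), THF, 0 °C to rt
Reagents that add atoms: none
Why: Fluoride cleavage of the three aryl silyl ethers; acetic acid protonates the phenoxides as they form, so ring C should not open by retro-oxa-Michael reaction, C2 should keep its configuration, and nothing acidic enough to cyclize the prenyl groups is present.

## Compound list

1 | phloroglucinol (benzene-1,3,5-triol) | Oc1cc(O)cc(O)c1 | starting material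
2 | prenyl bromide (1-bromo-3-methylbut-2-ene) | CC(C)=CCBr | starting material
3 | 2-prenylphloroglucinol | CC(C)=CCc1c(O)cc(O)cc1O | intermediate (not isolated)
4 | 2,4-diprenylphloroglucinol [2,4-bis(3-methylbut-2-en-1-yl)benzene-1,3,5-triol] | CC(C)=CCc1c(O)cc(O)c(CC=C(C)C)c1O | intermediate
5 | methyl 4-hydroxybenzoate | COC(=O)c1ccc(O)cc1 | starting material
6 | methyl 4-(triisopropylsilyloxy)benzoate | COC(=O)c1ccc(O[Si](C(C)C)(C(C)C)C(C)C)cc1 | intermediate
7 | methyl acetate | COC(C)=O | starting material
8 | lithium enolate of methyl acetate (lithium 1-methoxyethenolate) | [Li+].[O-]C(=C)OC | intermediate (not isolated)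
9 | methyl 3-oxo-3-[4-(triisopropylsilyloxy)phenyl]propanoate | COC(=O)CC(=O)c1ccc(O[Si](C(C)C)(C(C)C)C(C)C)cc1 | intermediate
10 | methyl (3R)-3-hydroxy-3-[4-(triisopropylsilyloxy)phenyl]propanoate | COC(=O)C[C@@H](O)c1ccc(O[Si](C(C)C)(C(C)C)C(C)C)cc1 | intermediate
11 | methyl (3R)-3-(triethylsilyloxy)-3-[4-(triisopropylsilyloxy)phenyl]propanoate | COC(=O)C[C@@H](O[Si](CC)(CC)CC)c1ccc(O[Si](C(C)C)(C(C)C)C(C)C)cc1 | intermediate
12 | (3R)-3-(triethylsilyloxy)-3-[4-(triisopropylsilyloxy)phenyl]propanoic acid | OC(=O)C[C@@H](O[Si](CC)(CC)CC)c1ccc(O[Si](C(C)C)(C(C)C)C(C)C)cc1 | intermediate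
13 | 3,5-dihydroxy-2,4-diprenylphenyl (3R)-3-(triethylsilyloxy)-3-[4-(triisopropylsilyloxy)phenyl]propanoate | CC(C)=CCc1c(O)c(CC=C(C)C)c(OC(=O)C[C@@H](O[Si](CC)(CC)CC)c2ccc(O[Si](C(C)C)(C(C)C)C(C)C)cc2)cc1O | intermediate
14 | 3,5-bis(tert-butyldimethylsilyloxy)-2,4-diprenylphenyl (3R)-3-(triethylsilyloxy)-3-[4-(triisopropylsilyloxy)phenyl]propanoate | CC(C)=CCc1c(O[Si](C)(C)C(C)(C)C)c(CC=C(C)C)c(OC(=O)C[C@@H](O[Si](CC)(CC)CC)c2ccc(O[Si](C(C)C)(C(C)C)C(C)C)cc2)cc1O[Si](C)(C)C(C)(C)C | intermediate (key-step precursor)
15 | 6-acyl-3,5-bis(tert-butyldimethylsilyloxy)-2,4-diprenylcyclohexa-2,4-dienone, acyl = (3R)-3-(triethylsilyloxy)-3-[4-(triisopropylsilyloxy)phenyl]propanoyl; both C6 epimers | CC(C)=CCC1=C(O[Si](C)(C)C(C)(C)C)C(CC=C(C)C)=C(O[Si](C)(C)C(C)(C)C)C(C(=O)C[C@@H](O[Si](CC)(CC)CC)c2ccc(O[Si](C(C)C)(C(C)C)C(C)C)cc2)C1=O | intermediate (not isolated)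
16 | (3R)-1-[4,6-bis(tert-butyldimethylsilyloxy)-2-hydroxy-3,5-diprenylphenyl]-3-(triethylsilyloxy)-3-[4-(triisopropylsilyloxy)phenyl]propan-1-one | CC(C)=CCc1c(O[Si](C)(C)C(C)(C)C)c(CC=C(C)C)c(O)c(C(=O)C[C@@H](O[Si](CC)(CC)CC)c2ccc(O[Si](C(C)C)(C(C)C)C(C)C)cc2)c1O[Si](C)(C)C(C)(C)C | intermediate (key-step product)
17 | (3R)-1-[4,6-bis(tert-butyldimethylsilyloxy)-2-hydroxy-3,5-diprenylphenyl]-3-hydroxy-3-[4-(triisopropylsilyloxy)phenyl]propan-1-one | CC(C)=CCc1c(O[Si](C)(C)C(C)(C)C)c(CC=C(C)C)c(O)c(C(=O)C[C@@H](O)c2ccc(O[Si](C(C)C)(C(C)C)C(C)C)cc2)c1O[Si](C)(C)C(C)(C)C | intermediate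
18 | (R)-alkoxy(triphenyl)phosphonium phenoxide zwitterion derived from 17 | CC(C)=CCc1c(O[Si](C)(C)C(C)(C)C)c(CC=C(C)C)c([O-])c(C(=O)C[C@@H](O[P+](c2ccccc2)(c2ccccc2)c2ccccc2)c2ccc(O[Si](C(C)C)(C(C)C)C(C)C)cc2)c1O[Si](C)(C)C(C)(C)C | intermediate (not isolated)
19 | (2S)-5,7-bis(tert-butyldimethylsilyloxy)-6,8-diprenyl-2-[4-(triisopropylsilyloxy)phenyl]chroman-4-one | CC(C)=CCc1c(O[Si](C)(C)C(C)(C)C)c(CC=C(C)C)c2c(c1O[Si](C)(C)C(C)(C)C)C(=O)C[C@@H](c1ccc(O[Si](C(C)C)(C(C)C)C(C)C)cc1)O2 | intermediate
20 | 6,8-diprenylnaringenin [(2S)-5,7-dihydroxy-2-(4-hydroxyphenyl)-6,8-bis(3-methylbut-2-en-1-yl)chroman-4-one] | CC(C)=CCc1c(O)c(CC=C(C)C)c2c(c1O)C(=O)C[C@@H](c1ccc(O)cc1)O2 | target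

## Step count and least certain steps

Total: 12 steps. Longest linear sequence: 11 steps (5 to 20, steps 2–12); step 1 supplies the second fragment.

**Step 9 (key step).**
- Risk: escape of the radical pair from the solvent cage, which fragments the ester instead of rearranging it, and stalling of the photolysis once 16 absorbs most of the light. The crowded recombination site, flanked by a silyloxy group, and bonding at the prenyl-bearing carbons could add to the loss.
- Fallback: move the acyl shift ahead of prenylation; it sets out from 12 and 1 and comes back at 16. Acid 12 is esterified (EDC·HCl, DMAP) with a large excess of 1 to give 3,5-dihydroxyphenyl (3R)-3-(triethylsilyloxy)-3-[4-(triisopropylsilyloxy)phenyl]propanoate F1. Photolysis at 254 nm, in which both ortho carbons and the para carbon lead to the same ketone, gives (3R)-3-(triethylsilyloxy)-1-(2,4,6-trihydroxyphenyl)-3-[4-(triisopropylsilyloxy)phenyl]propan-1-one F2. Double C-prenylation of this acylphloroglucinol with 2 and DBU in THF gives (3R)-3-(triethylsilyloxy)-1-(2,4,6-trihydroxy-3,5-diprenylphenyl)-3-[4-(triisopropylsilyloxy)phenyl]propan-1-one F3. TBSCl (2.1 equiv) and imidazole then silylate the para hydroxyl and one ortho hydroxyl and leave the chelated one, which gives 16.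

**Step 11 (Mitsunobu closure).**
- Risk: partial ionization of the activated benzylic C–O bond, which the para-silyloxy group favours, or E1cB elimination across C2–C3 followed by non-selective re-closure. Either erodes the enantiomeric purity at C2.
- Fallback: secure C2 by catalyst control; it sets out from 19 of insufficient purity and comes back at 19. Asymmetric transfer hydrogenation with RhCl(Cp*)[(R,R)-TsDPEN] and HCO2H/Et3N in EtOAc should, by analogy with aryl ketone reduction, consume the (2R)-enantiomer as the cis-alcohol (2R,4R)-5,7-bis(tert-butyldimethylsilyloxy)-6,8-diprenyl-2-[4-(triisopropylsilyloxy)phenyl]chroman-4-ol F4, which is separated. The (2S)-ketone 19 is left behind. The peri silyloxy group may slow the reduction, and the enantiomeric catalyst would be used if the sense proved opposite.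

**Step 7 (mono-esterification).**
- Risk: over-acylation and acylation at the hindered hydroxyl, which would consume the chiral acid in a statistical reaction.
- Fallback: move the statistical event onto the achiral fragment; it sets out from 4 and comes back at 14. Exhaustive silylation of 4 (TBSOTf, 2,6-lutidine) gives 1,3,5-tris(tert-butyldimethylsilyloxy)-2,4-diprenylbenzene F5. One of its two equivalent, less hindered silyl ethers is removed with one equivalent of TBAF at −78 °C to give 3,5-bis(tert-butyldimethylsilyloxy)-2,4-diprenylphenol F6; over-cleaved material is resilylated. Esterification of the single hydroxyl of F6 with 12 (EDC·HCl, DMAP) gives 14 directly.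

**Step 1 (double C-prenylation).**
- Risk: poor control over the degree and site of alkylation (O-alkylation, geminal dialkylation, a third prenylation), leaving 4 as a minor component.
- Fallback: directed metalation; it sets out from 1 and comes back at 4. MOMCl and i-Pr2NEt give 1,3,5-tris(methoxymethoxy)benzene F7. Lithiation between two MOM ethers (n-BuLi, THF, 0 °C) and alkylation with 2 (CuBr·SMe2) gives 1,3,5-tris(methoxymethoxy)-2-prenylbenzene F8. A second lithiation and alkylation gives 1,3,5-tris(methoxymethoxy)-2,4-diprenylbenzene F9. Catalytic HCl in MeOH at rt, kept mild to avoid chroman formation, releases 4.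

## Further compounds

F1 | step 9 | 3,5-dihydroxyphenyl (3R)-3-(triethylsilyloxy)-3-[4-(triisopropylsilyloxy)phenyl]propanoate | Oc1cc(O)cc(OC(=O)C[C@@H](O[Si](CC)(CC)CC)c2ccc(O[Si](C(C)C)(C(C)C)C(C)C)cc2)c1
F2 | step 9 | (3R)-3-(triethylsilyloxy)-1-(2,4,6-trihydroxyphenyl)-3-[4-(triisopropylsilyloxy)phenyl]propan-1-one | Oc1cc(O)c(C(=O)C[C@@H](O[Si](CC)(CC)CC)c2ccc(O[Si](C(C)C)(C(C)C)C(C)C)cc2)c(O)c1
F3 | step 9 | (3R)-3-(triethylsilyloxy)-1-(2,4,6-trihydroxy-3,5-diprenylphenyl)-3-[4-(triisopropylsilyloxy)phenyl]propan-1-one | CC(C)=CCc1c(O)c(CC=C(C)C)c(O)c(C(=O)C[C@@H](O[Si](CC)(CC)CC)c2ccc(O[Si](C(C)C)(C(C)C)C(C)C)cc2)c1O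
F4 | step 11 | (2R,4R)-5,7-bis(tert-butyldimethylsilyloxy)-6,8-diprenyl-2-[4-(triisopropylsilyloxy)phenyl]chroman-4-ol | CC(C)=CCc1c(O[Si](C)(C)C(C)(C)C)c(CC=C(C)C)c2c(c1O[Si](C)(C)C(C)(C)C)[C@H](O)C[C@H](c1ccc(O[Si](C(C)C)(C(C)C)C(C)C)cc1)O2
F5 | step 7 | 1,3,5-tris(tert-butyldimethylsilyloxy)-2,4-diprenylbenzene | CC(C)=CCc1c(O[Si](C)(C)C(C)(C)C)cc(O[Si](C)(C)C(C)(C)C)c(CC=C(C)C)c1O[Si](C)(C)C(C)(C)C
F6 | step 7 | 3,5-bis(tert-butyldimethylsilyloxy)-2,4-diprenylphenol | CC(C)=CCc1c(O)cc(O[Si](C)(C)C(C)(C)C)c(CC=C(C)C)c1O[Si](C)(C)C(C)(C)C
F7 | step 1 | 1,3,5-tris(methoxymethoxy)benzene | COCOc1cc(OCOC)cc(OCOC)c1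
F8 | step 1 | 1,3,5-tris(methoxymethoxy)-2-prenylbenzene | COCOc1cc(OCOC)c(CC=C(C)C)c(OCOC)c1
F9 | step 1 | 1,3,5-tris(methoxymethoxy)-2,4-diprenylbenzene | COCOc1cc(OCOC)c(CC=C(C)C)c(OCOC)c1CC=C(C)C
A1 | alternative 1 | (2S)-4'-O-tert-butyldimethylsilyl-6,8-diprenylnaringenin | CC(C)=CCc1c(O)c(CC=C(C)C)c2c(c1O)C(=O)C[C@@H](c1ccc(O[Si](C)(C)C(C)(C)C)cc1)O2
A2 | alternative 1 | (2S)-5-bromo-2-[4-(tert-butyldimethylsilyloxy)phenyl]-2,3-dihydro-4H-pyran-4-one | O=C1C[C@@H](c2ccc(O[Si](C)(C)C(C)(C)C)cc2)OC=C1Br
A3 | alternative 1 | 1-methoxy-2,4-diprenyl-1,3-bis(trimethylsilyloxy)buta-1,3-diene | COC(O[Si](C)(C)C)=C(CC=C(C)C)C(O[Si](C)(C)C)=CCC=C(C)C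
A4 | alternative 2 | (2S)-5,7,4'-tris-O-methoxymethyl-6,8-diprenylnaringenin | CC(C)=CCc1c(OCOC)c(CC=C(C)C)c2c(c1OCOC)C(=O)C[C@@H](c1ccc(OCOC)cc1)O2
A5 | alternative 2 | 5,7,4'-tris(methoxymethoxy)-6,8-diprenylflavone | CC(C)=CCc1c(OCOC)c(CC=C(C)C)c2oc(-c3ccc(OCOC)cc3)cc(=O)c2c1OCOC
A6 | alternative 3 | (2S)-5,7,4'-tris-O-tert-butyldimethylsilyl-6,8-diprenylnaringenin | CC(C)=CCc1c(O[Si](C)(C)C(C)(C)C)c(CC=C(C)C)c2c(c1O[Si](C)(C)C(C)(C)C)C(=O)C[C@@H](c1ccc(O[Si](C)(C)C(C)(C)C)cc1)O2
A7 | alternative 3 | 5,7-bis(tert-butyldimethylsilyloxy)-2-[4-(tert-butyldimethylsilyloxy)phenyl]-4-methylene-6,8-diprenyl-4H-1,3-benzodioxine | C=C1OC(c2ccc(O[Si](C)(C)C(C)(C)C)cc2)Oc2c(CC=C(C)C)c(O[Si](C)(C)C(C)(C)C)c(CC=C(C)C)c(O[Si](C)(C)C(C)(C)C)c21
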